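**Plan**

- Retrosynthetic cuts: (1) the three O-benzyl bonds; (2) the aryl ether bond O1–C8a of the dihydropyranone (ring C), leaving an open-chain (S)-β-hydroxy ketone with fluorine on the future C8a; (3) the C4–C4a ketone–arene bond, leaving a fluoroarene and an (S)-β-hydroxy Weinreb amide; (4) the arene–piperidine C–C bond and the piperidine N–CH2 bond, leaving an aryl iodide and the N-sulfinyl imine of 5-chloropentanal.
- Forward order: the piperidine ring is closed first on the benzene ring A, the three-carbon chain carrying ring B is joined by acylation at the C–H between F and OBn, ring C is closed last, and the benzyl ethers are then removed.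
- Enabling feature: C8a of ring A is ortho to the C4 carbonyl and meta to the oxygens on C5 and C7, so a fluoride on C8a is displaced by the C2 alkoxide through a Meisenheimer complex that unloads into C4=O. The normally nucleophilic phloroglucinol carbon thus acts as the electrophile, and the same fluorine acidifies the neighbouring C–H through which the chain is attached.
- Because only C8a carries a leaving group while the other ortho oxygen (on C5) is a benzyl ether, the closure fixes the piperidine at C6 rather than C8 and carries the C2 configuration through without any chalcone/oxa-Michael equilibrium.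
- Stereochemistry: piperidine C2 (R) from chelate-controlled aryl Grignard addition to the (R)-tert-butanesulfinyl imine; flavanone C2 (S) from Noyori–Ikariya transfer hydrogenation of a β-keto amide with the (S,S) catalyst.

Key step: step 10

Assumption: iodination of 5-fluororesorcinol with I2/NaHCO3 in water is taken to occur at C2 (between the hydroxyls, para to fluorine), as it does for resorcinol itself.

**Route**

Step 1
Reactants: 1 5-fluorobenzene-1,3-diol
Product: 2 5-fluoro-2-iodobenzene-1,3-diol
Conditions: I2, NaHCO3, H2O, 0 °C → rt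
Reagents that add atoms: iodine, II
Why: Electrophilic aromatic iodination of a resorcinol under aqueous bicarbonate should take place at the doubly ortho-activated C2, here also para to fluorine, which puts the halogen on the carbon that will carry the piperidine.

Step 2
Reactants: 2 5-fluoro-2-iodobenzene-1,3-diol
Product: 3 1,3-bis(benzyloxy)-5-fluoro-2-iodobenzene
Conditions: BnBr, K2CO3, DMF, rt
Reagents that add atoms: benzyl bromide, BrCc1ccccc1
Why: Williamson ether synthesis on both phenols gives benzyl ethers that should survive the organometallic, acidic and basic steps and come off together by hydrogenolysis at the end.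

Step 3
Reactants: 4 5-chloropentanal; 5 (R)-2-methylpropane-2-sulfinamide
Product: 6 (R,E)-N-(5-chloropentylidene)-2-methylpropane-2-sulfinamide
Conditions: MgSO4, pyridinium p-toluenesulfonate (cat.), CH2Cl2, rt
Reagents that add atoms: none
Why: Acid-catalysed condensation of an aldehyde with tert-butanesulfinamide under dehydrating conditions is the standard entry to the (E)-N-sulfinyl aldimine and leaves the alkyl chloride untouched.

Step 4
Reactants: 3 1,3-bis(benzyloxy)-5-fluoro-2-iodobenzene; 6 (R,E)-N-(5-chloropentylidene)-2-methylpropane-2-sulfinamide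
Product: 8 (R)-N-[(1R)-1-[2,6-bis(benzyloxy)-4-fluorophenyl]-5-chloropentyl]-2-methylpropane-2-sulfinamide, via arylmagnesium chloride 7 (not isolated)
Conditions: i-PrMgCl·LiCl, THF, 0 °C → rt; then 6, CH2Cl2, −78 → −20 °C; aq. NH4Cl
Reagents that add atoms: none
Why: Iodine–magnesium exchange gives the aryl Grignard reagent regiospecifically, and its 1,2-addition to the N-sulfinyl aldimine in a mainly non-coordinating solvent should pass through the six-membered magnesium chelate that delivers the aryl group to the imine face syn to the sulfinyl oxygen, setting the (R) benzylic stereocenter under auxiliary control.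

Step 5
Reactants: 8 (R)-N-[(1R)-1-[2,6-bis(benzyloxy)-4-fluorophenyl]-5-chloropentyl]-2-methylpropane-2-sulfinamide
Product: 10 (2R)-2-[2,6-bis(benzyloxy)-4-fluorophenyl]piperidine, via aminium chloride 9 (not isolated)
Conditions: HCl (4 M in dioxane), MeOH, 0 °C → rt; evaporate; K2CO3, NaI (cat.), MeCN, 60 °C
Reagents that add atoms: none
Why: Acidic methanolysis cleaves the N–S bond and the liberated primary amine should close the piperidine by intramolecular SN2 displacement of the primary chloride (6-exo-tet) without touching the benzylic stereocenter.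

Step 6
Reactants: 10 (2R)-2-[2,6-bis(benzyloxy)-4-fluorophenyl]piperidine
Product: 11 (2R)-2-[2,6-bis(benzyloxy)-4-fluorophenyl]-1-methylpiperidine
Conditions: aq. HCHO, NaBH(OAc)3, ClCH2CH2Cl, rt
Reagents that add atoms: formaldehyde, C=O
Why: Reductive amination with formaldehyde and NaBH(OAc)3 should methylate the secondary amine once, with no quaternization and no effect on the stereocenter.

Step 7
Reactants: 12 4-(benzyloxy)benzoyl chloride; 13 N-methoxy-N-methylacetamide
Product: 14 3-[4-(benzyloxy)phenyl]-N-methoxy-N-methyl-3-oxopropanamide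
Conditions: 13, LiN(SiMe3)2 (2.1 equiv), THF, −78 °C; then 12, −78 → 0 °C; aq. NH4Cl
Reagents that add atoms: none
Why: Crossed Claisen-type C-acylation of the lithium amide enolate by the aroyl chloride, with the second equivalent of base taking up the acidic product, should give the β-keto Weinreb amide.

Step 8
Reactants: 14 3-[4-(benzyloxy)phenyl]-N-methoxy-N-methyl-3-oxopropanamide
Product: 15 (3S)-3-[4-(benzyloxy)phenyl]-3-hydroxy-N-methoxy-N-methylpropanamide
Conditions: RuCl(p-cymene)[(S,S)-TsDPEN] (1 mol %), HCO2H–Et3N (5:2), EtOAc, 35 °C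
Reagents that add atoms: none
Why: Noyori–Ikariya asymmetric transfer hydrogenation of the aryl ketone with the (S,S) catalyst should give the (S) benzylic alcohol under catalyst control, in the same sense as for acetophenone, and leaves the benzyl ether and the N–O bond intact.

Step 9
Reactants: 11 (2R)-2-[2,6-bis(benzyloxy)-4-fluorophenyl]-1-methylpiperidine; 15 (3S)-3-[4-(benzyloxy)phenyl]-3-hydroxy-N-methoxy-N-methylpropanamide
Product: 19 (3S)-1-{2,4-bis(benzyloxy)-6-fluoro-3-[(2R)-1-methylpiperidin-2-yl]phenyl}-3-[4-(benzyloxy)phenyl]-3-hydroxypropan-1-one, via aryllithium 16 (not isolated), via arylmagnesium bromide 17 (not isolated), via chloromagnesium alkoxide 18 (not isolated)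
Conditions: 11, n-BuLi, THF, −78 °C; MgBr2·OEt2, −78 → −30 °C; then 15 pretreated with i-PrMgCl (1.0 equiv, THF, −40 °C); −30 → 10 °C; aq. NH4Cl
Reagents that add atoms: none
Why: Fluorine-directed ortho-lithiation at the C–H flanked by F and OBn (the two such positions of 11 are equivalent), transmetalation to the thermally stable aryl Grignard reagent and Weinreb ketone synthesis on the pre-formed magnesium alkoxide of 15 should give the aryl ketone without over-addition and without touching either stereocenter.

Step 10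
Reactants: 19 (3S)-1-{2,4-bis(benzyloxy)-6-fluoro-3-[(2R)-1-methylpiperidin-2-yl]phenyl}-3-[4-(benzyloxy)phenyl]-3-hydroxypropan-1-one
Product: 21 (2S)-5,7-bis(benzyloxy)-2-[4-(benzyloxy)phenyl]-6-[(2R)-1-methylpiperidin-2-yl]-2,3-dihydro-4H-chromen-4-one, via potassium alkoxide 20 (not isolated)
Conditions: KN(SiMe3)2 (1.0 equiv), 18-crown-6, THF, −78 → −20 °C; AcOH quench at −20 °C
Reagents that add atoms: none
Why: Deprotonation gives the C2 alkoxide, which attacks the fluorine-bearing ring carbon ipso to form a Meisenheimer complex whose negative charge rests on C4a, C6 and C8 and is taken up from C4a by the C4 carbonyl, and loss of fluoride restores the arene and leaves the dihydropyranone. The closest known reaction type is the intramolecular SNAr O-arylation of ortho-fluoroaryl ketones used to make chromanones, flavones and xanthones. The six-membered ring O1–C2–C3–C4–C4a–C8a closes as a 6-endo-trig addition–elimination, the accepting C8a=C4a–C4=O unit lying inside the new ring. No stereocenter is formed: C2 keeps the (S) configuration set in step 8 because its C–O bond is never broken and no chalcone is passed through, and the piperidine center is a spectator. The step needs site selectivity between the two carbons ortho to the ketone, which is secured because only C8a carries fluorine (by far the better SNAr leaving group and the less hindered position) while C5 carries a benzyl ether, so the piperidine must end at C6 and not at C8. It also needs the ring closure to outrun retro-aldol cleavage and E1cB dehydration of the aldolate, for which the alkoxide is formed quantitatively at low temperature with a crown-ether-separated potassium counter-ion (no chelate to the carbonyl oxygen) and the mixture is quenched with acetic acid before warming.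

Step 11
Reactants: 21 (2S)-5,7-bis(benzyloxy)-2-[4-(benzyloxy)phenyl]-6-[(2R)-1-methylpiperidin-2-yl]-2,3-dihydro-4H-chromen-4-one
Product: 22 (2S)-5,7-dihydroxy-2-(4-hydroxyphenyl)-6-[(2R)-1-methylpiperidin-2-yl]-2,3-dihydro-4H-chromen-4-one
Conditions: H2 (1 atm), Pd/C (10 %), EtOAc–MeOH, rt
Reagents that add atoms: none
Why: Hydrogenolysis of the three aryl benzyl ethers over Pd/C under neutral conditions should free the phenols much faster than the cyclic benzylic C–O and C–N bonds are cleaved, and with no base present to open the flavanone both stereocenters are retained.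

**Compound list**

1 | 5-fluorobenzene-1,3-diol | Oc1cc(O)cc(F)c1 | starting material
2 | 5-fluoro-2-iodobenzene-1,3-diol | Oc1cc(F)cc(O)c1I | intermediate
3 | 1,3-bis(benzyloxy)-5-fluoro-2-iodobenzene | Fc1cc(OCc2ccccc2)c(I)c(OCc2ccccc2)c1 | intermediate
4 | 5-chloropentanal | O=CCCCCCl | starting material
5 | (R)-2-methylpropane-2-sulfinamide | CC(C)(C)[S@@](=O)N | starting material
6 | (R,E)-N-(5-chloropentylidene)-2-methylpropane-2-sulfinamide | CC(C)(C)[S@@](=O)/N=C/CCCCCl | intermediate
7 | [2,6-bis(benzyloxy)-4-fluorophenyl]magnesium chloride | Fc1cc(OCc2ccccc2)c([Mg]Cl)c(OCc2ccccc2)c1 | intermediate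
8 | (R)-N-[(1R)-1-[2,6-bis(benzyloxy)-4-fluorophenyl]-5-chloropentyl]-2-methylpropane-2-sulfinamide | CC(C)(C)[S@@](=O)N[C@H](CCCCCl)c1c(OCc2ccccc2)cc(F)cc1OCc1ccccc1 | intermediate
9 | (1R)-1-[2,6-bis(benzyloxy)-4-fluorophenyl]-5-chloropentan-1-aminium chloride | [Cl-].[NH3+][C@H](CCCCCl)c1c(OCc2ccccc2)cc(F)cc1OCc1ccccc1 | intermediate
10 | (2R)-2-[2,6-bis(benzyloxy)-4-fluorophenyl]piperidine | N1CCCC[C@@H]1c1c(OCc2ccccc2)cc(F)cc1OCc1ccccc1 | intermediate
11 | (2R)-2-[2,6-bis(benzyloxy)-4-fluorophenyl]-1-methylpiperidine | CN1CCCC[C@@H]1c1c(OCc2ccccc2)cc(F)cc1OCc1ccccc1 | intermediate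
12 | 4-(benzyloxy)benzoyl chloride | O=C(Cl)c1ccc(OCc2ccccc2)cc1 | starting material
13 | N-methoxy-N-methylacetamide | CON(C)C(C)=O | starting material
14 | 3-[4-(benzyloxy)phenyl]-N-methoxy-N-methyl-3-oxopropanamide | CON(C)C(=O)CC(=O)c1ccc(OCc2ccccc2)cc1 | intermediate
15 | (3S)-3-[4-(benzyloxy)phenyl]-3-hydroxy-N-methoxy-N-methylpropanamide | CON(C)C(=O)C[C@H](O)c1ccc(OCc2ccccc2)cc1 | intermediate
16 | {2,4-bis(benzyloxy)-6-fluoro-3-[(2R)-1-methylpiperidin-2-yl]phenyl}lithium | CN1CCCC[C@@H]1c1c(OCc2ccccc2)cc(F)c([Li])c1OCc1ccccc1 | intermediate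
17 | {2,4-bis(benzyloxy)-6-fluoro-3-[(2R)-1-methylpiperidin-2-yl]phenyl}magnesium bromide | CN1CCCC[C@@H]1c1c(OCc2ccccc2)cc(F)c([Mg]Br)c1OCc1ccccc1 | intermediate
18 | chloromagnesium (1S)-1-[4-(benzyloxy)phenyl]-3-[methoxy(methyl)amino]-3-oxopropan-1-olate | CON(C)C(=O)C[C@H](O[Mg]Cl)c1ccc(OCc2ccccc2)cc1 | intermediate
19 | (3S)-1-{2,4-bis(benzyloxy)-6-fluoro-3-[(2R)-1-methylpiperidin-2-yl]phenyl}-3-[4-(benzyloxy)phenyl]-3-hydroxypropan-1-one | CN1CCCC[C@@H]1c1c(OCc2ccccc2)cc(F)c(C(=O)C[C@H](O)c2ccc(OCc3ccccc3)cc2)c1OCc1ccccc1 | intermediate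
20 | potassium (1S)-3-{2,4-bis(benzyloxy)-6-fluoro-3-[(2R)-1-methylpiperidin-2-yl]phenyl}-1-[4-(benzyloxy)phenyl]-3-oxopropan-1-olate | CN1CCCC[C@@H]1c1c(OCc2ccccc2)cc(F)c(C(=O)C[C@H]([O-])c2ccc(OCc3ccccc3)cc2)c1OCc1ccccc1.[K+] | intermediate
21 | (2S)-5,7-bis(benzyloxy)-2-[4-(benzyloxy)phenyl]-6-[(2R)-1-methylpiperidin-2-yl]-2,3-dihydro-4H-chromen-4-one | CN1CCCC[C@@H]1c1c(OCc2ccccc2)cc2c(c1OCc1ccccc1)C(=O)C[C@@H](c1ccc(OCc3ccccc3)cc1)O2 | intermediate
22 | (2S)-5,7-dihydroxy-2-(4-hydroxyphenyl)-6-[(2R)-1-methylpiperidin-2-yl]-2,3-dihydro-4H-chromen-4-one | CN1CCCC[C@@H]1c1c(O)cc2c(c1O)C(=O)C[C@@H](c1ccc(O)cc1)O2 | target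

**Step count and risks**

Total steps: 11. Longest linear sequence: 8 steps (1, 2, 4, 5, 6, 9, 10, 11).

Steps most likely to fail:

Step 10. Retro-aldol cleavage or E1cB dehydration of the aldolate may outrun the ring closure, and base-induced opening of the product could erode the configuration at C2. The fallback sets out from 19 and comes back at 21. Compound 19 is oxidized with Dess–Martin periodinane in CH2Cl2 to 1-{2,4-bis(benzyloxy)-6-fluoro-3-[(2R)-1-methylpiperidin-2-yl]phenyl}-3-[4-(benzyloxy)phenyl]propane-1,3-dione F1, which cannot undergo retro-aldol or elimination. K2CO3 in DMF at 80 °C then closes the same aryl ether bond by SNAr of the enol oxygen to give 5,7-bis(benzyloxy)-2-[4-(benzyloxy)phenyl]-6-[(2R)-1-methylpiperidin-2-yl]-4H-chromen-4-one F2. Asymmetric hydrogenation of F2 with a chiral ruthenium N-heterocyclic carbene catalyst, generated from Ru(cod)(2-methylallyl)2, the imidazolinium salt SINpEt·HBF4 and KOt-Bu with the ligand enantiomer chosen for 2S, should give mainly the cis alcohol (2S,4S)-5,7-bis(benzyloxy)-2-[4-(benzyloxy)phenyl]-6-[(2R)-1-methylpiperidin-2-yl]-3,4-dihydro-2H-chromen-4-ol F3. Dess–Martin oxidation of F3 returns the route to 21.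

Step 4. The two coordinating ortho benzyloxy groups and residual THF may favour a non-chelated transition state and so lower the facial selectivity, and the hindered aryl Grignard reagent may deprotonate the enolizable aldimine instead of adding to it. The fallback sets out from 7 and comes back at 10; it reverses the polarity of the C–C bond formation. Quenching 7 with DMF gives 2,6-bis(benzyloxy)-4-fluorobenzaldehyde F4. Condensation with (S)-2-methylpropane-2-sulfinamide (Ti(OEt)4, THF) gives the non-enolizable (S,E)-N-[2,6-bis(benzyloxy)-4-fluorobenzylidene]-2-methylpropane-2-sulfinamide F5. Addition of 4-chlorobutylmagnesium bromide in CH2Cl2 at −48 °C, the best-precedented class of sulfinimine additions, should give (S)-N-[(1R)-1-[2,6-bis(benzyloxy)-4-fluorophenyl]-5-chloropentyl]-2-methylpropane-2-sulfinamide F6, the sulfur epimer of 8. Under the conditions of step 5, F6 gives 10.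

Step 9. The ortho-fluoroaryllithium may lose LiF (aryne formation) during transmetalation, and acyl transfer from the doubly ortho-substituted aryl Grignard reagent to the amide may be slow enough for enolization of the amide to compete. The fallback sets out from 15 and from aryllithium 16 and comes back at 19; it replaces acylation by carbonyl addition and oxidation. Compound 15 is silylated (TBSCl, imidazole, DMF) to (3S)-3-[4-(benzyloxy)phenyl]-3-[(tert-butyldimethylsilyl)oxy]-N-methoxy-N-methylpropanamide F7. Reduction with i-Bu2AlH in THF at −78 °C gives (3S)-3-[4-(benzyloxy)phenyl]-3-[(tert-butyldimethylsilyl)oxy]propanal F8. Aryllithium 16 is added to F8 at −78 °C, where it does not lose LiF, to give (3S)-1-{2,4-bis(benzyloxy)-6-fluoro-3-[(2R)-1-methylpiperidin-2-yl]phenyl}-3-[4-(benzyloxy)phenyl]-3-[(tert-butyldimethylsilyl)oxy]propan-1-ol F9 as a mixture of epimers at the new carbinol carbon, which does not matter. Dess–Martin oxidation gives (3S)-1-{2,4-bis(benzyloxy)-6-fluoro-3-[(2R)-1-methylpiperidin-2-yl]phenyl}-3-[4-(benzyloxy)phenyl]-3-[(tert-butyldimethylsilyl)oxy]propan-1-one F10, and HF·pyridine in THF at 0 °C removes the silyl group to give 19.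

**Further compounds**

F1 | step 10 | 1-{2,4-bis(benzyloxy)-6-fluoro-3-[(2R)-1-methylpiperidin-2-yl]phenyl}-3-[4-(benzyloxy)phenyl]propane-1,3-dione | CN1CCCC[C@@H]1c1c(OCc2ccccc2)cc(F)c(C(=O)CC(=O)c2ccc(OCc3ccccc3)cc2)c1OCc1ccccc1
F2 | step 10 | 5,7-bis(benzyloxy)-2-[4-(benzyloxy)phenyl]-6-[(2R)-1-methylpiperidin-2-yl]-4H-chromen-4-one | CN1CCCC[C@@H]1c1c(OCc2ccccc2)cc2oc(-c3ccc(OCc4ccccc4)cc3)cc(=O)c2c1OCc1ccccc1
F3 | step 10 | (2S,4S)-5,7-bis(benzyloxy)-2-[4-(benzyloxy)phenyl]-6-[(2R)-1-methylpiperidin-2-yl]-3,4-dihydro-2H-chromen-4-ol | CN1CCCC[C@@H]1c1c(OCc2ccccc2)cc2c(c1OCc1ccccc1)[C@@H](O)C[C@@H](c1ccc(OCc3ccccc3)cc1)O2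
F4 | step 4 | 2,6-bis(benzyloxy)-4-fluorobenzaldehyde | O=Cc1c(OCc2ccccc2)cc(F)cc1OCc1ccccc1
F5 | step 4 | (S,E)-N-[2,6-bis(benzyloxy)-4-fluorobenzylidene]-2-methylpropane-2-sulfinamide | CC(C)(C)[S@](=O)/N=C/c1c(OCc2ccccc2)cc(F)cc1OCc1ccccc1
F6 | step 4 | (S)-N-[(1R)-1-[2,6-bis(benzyloxy)-4-fluorophenyl]-5-chloropentyl]-2-methylpropane-2-sulfinamide | CC(C)(C)[S@](=O)N[C@H](CCCCCl)c1c(OCc2ccccc2)cc(F)cc1OCc1ccccc1
F7 | step 9 | (3S)-3-[4-(benzyloxy)phenyl]-3-[(tert-butyldimethylsilyl)oxy]-N-methoxy-N-methylpropanamide | CON(C)C(=O)C[C@H](O[Si](C)(C)C(C)(C)C)c1ccc(OCc2ccccc2)cc1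
F8 | step 9 | (3S)-3-[4-(benzyloxy)phenyl]-3-[(tert-butyldimethylsilyl)oxy]propanal | O=CC[C@H](O[Si](C)(C)C(C)(C)C)c1ccc(OCc2ccccc2)cc1
F9 | step 9 | (3S)-1-{2,4-bis(benzyloxy)-6-fluoro-3-[(2R)-1-methylpiperidin-2-yl]phenyl}-3-[4-(benzyloxy)phenyl]-3-[(tert-butyldimethylsilyl)oxy]propan-1-ol (both C1 epimers) | CN1CCCC[C@@H]1c1c(OCc2ccccc2)cc(F)c(C(O)C[C@H](O[Si](C)(C)C(C)(C)C)c2ccc(OCc3ccccc3)cc2)c1OCc1ccccc1
F10 | step 9 | (3S)-1-{2,4-bis(benzyloxy)-6-fluoro-3-[(2R)-1-methylpiperidin-2-yl]phenyl}-3-[4-(benzyloxy)phenyl]-3-[(tert-butyldimethylsilyl)oxy]propan-1-one | CN1CCCC[C@@H]1c1c(OCc2ccccc2)cc(F)c(C(=O)C[C@H](O[Si](C)(C)C(C)(C)C)c2ccc(OCc3ccccc3)cc2)c1OCc1ccccc1
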